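The target is a 1-tetralone in which the C1 carbonyl and the C4 diarylmethine sit ortho on ring A, with C2 and C3 forming a trans-2-butene unit between them. Cutting C1–C2 and C3–C4 therefore reveals an o-formyl diarylmethane, a latent o-quinodimethane, and an (E)-2-butene equivalent as dienophile. In the key step, light turns 6-(3,4-dimethoxybenzyl)isovanillin pivalate into its hydroxy-o-quinodimethane, which a chiral titanium TADDOLate unites with tiglic aldehyde in an endo Diels–Alder reaction, closing ring B and fixing C3 and C4. Oxidation of the carbinol and retro-Claisen deformylation then remove the activating formyl group, free the phenol and set the enolizable C2 by equilibration.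

Key step: step 3

Assumption: the (R,R)-configured TADDOL ligand is taken to deliver the (3S,4R) series. The sense of induction would be checked on adduct 8, and the equally available (S,S)-ligand used if it proves opposite.

Step 1
Reactants: 1 2-bromo-5-hydroxy-4-methoxybenzaldehyde (6-bromoisovanillin)
Product: 2 4-bromo-5-formyl-2-methoxyphenyl pivalate
Conditions: PivCl, Et3N, DMAP (cat.), CH2Cl2, 0 °C to rt
Reagents that add atoms: pivaloyl chloride, CC(C)(C)C(=O)Cl
Why: Acylation of the phenol with an acid chloride under nucleophilic catalysis by DMAP should be clean, and the α-hydrogen-free pivalate masks the phenol through steps 2 to 4 and falls off under the methoxide of step 5.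

Step 2
Reactants: 2 4-bromo-5-formyl-2-methoxyphenyl pivalate; 3 3,4-dimethoxybenzyl chloride
Product: 5 4-(3,4-dimethoxybenzyl)-5-formyl-2-methoxyphenyl pivalate, via (3,4-dimethoxybenzyl)zinc chloride 4 (not isolated)
Conditions: 3, Zn dust, LiCl, THF, rt; then 2, Pd(OAc)2 (2 mol%), SPhos (4 mol%), THF, 0 °C to rt
Reagents that add atoms: none
Why: Negishi coupling, in which zinc inserts into the benzylic C–Cl bond with LiCl assistance and zerovalent palladium formed from Pd(OAc)2/SPhos adds oxidatively to the C–Br bond activated by the ortho-formyl group, so that C(sp2)–C(sp3) coupling should outrun addition of the mild benzylzinc reagent to the electron-rich aldehyde or the pivalate.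

Step 3
Reactants: 5 4-(3,4-dimethoxybenzyl)-5-formyl-2-methoxyphenyl pivalate; 6 tiglic aldehyde, (E)-2-methylbut-2-enal (3 equiv)
Product: 8 (1S,2R,3S,4R)-4-(3,4-dimethoxyphenyl)-1-hydroxy-6-methoxy-2,3-dimethyl-7-(pivaloyloxy)-1,2,3,4-tetrahydronaphthalene-2-carbaldehyde, via (E,E)-hydroxy-o-quinodimethane 7 (not isolated)
Conditions: Ti(Oi-Pr)4 (1.2 equiv), (R,R)-TADDOL (1.3 equiv), hν (366 nm), degassed toluene, rt
Reagents that add atoms: none
Why: Excitation of the aryl aldehyde and intersystem crossing trigger a 1,5-hydrogen transfer from the doubly benzylic CH2 to the carbonyl oxygen, and the biradical relaxes to the (E,E)-dienol 7 (the (Z)-enol merely returns to 5 by a 1,5-hydrogen shift), whose hydroxyl is taken up as a Ti–O bond on the TADDOL-bearing titanium centre that also binds the carbonyl oxygen of 6. The closest known reaction type is the photoenolization/Diels–Alder reaction of 2-alkyl- and 2-benzylbenzaldehydes with electron-poor alkenes, including its Ti(Oi-Pr)4-promoted and chiral titanium TADDOLate variants with hindered enones. Ring B is closed by an intermolecular, titanium-templated endo [4+2] cycloaddition that restores the aromaticity of ring A, the C3–C4 bond running ahead of the C1–C2 bond. C3 and C4 follow from the outward aryl group of the dienol, the endo formyl group and the retained (E) geometry of 6 (aryl cis to formyl, hence trans to the 3-methyl group); the quaternary C2 follows from the same suprafacial addition, C1 from the outward hydroxyl, and the absolute sense from the TADDOL ligand shielding one face of the bound enal. The step needs regioselectivity (formyl-bearing carbon next to the carbinol carbon), endo selectivity and facial selectivity: the first is secured by the oxygen donor, which makes the benzhydryl terminus the nucleophilic end of the diene, and by the Ti–O tether, the second by the same two-point binding, and the third by the ligand. The hindered trisubstituted enal is the weak point, offset by its excess and by the templating.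

Step 4
Reactants: 8 (1S,2R,3S,4R)-4-(3,4-dimethoxyphenyl)-1-hydroxy-6-methoxy-2,3-dimethyl-7-(pivaloyloxy)-1,2,3,4-tetrahydronaphthalene-2-carbaldehyde
Product: 9 (2S,3S,4R)-4-(3,4-dimethoxyphenyl)-6-methoxy-2,3-dimethyl-1-oxo-7-(pivaloyloxy)-1,2,3,4-tetrahydronaphthalene-2-carbaldehyde
Conditions: Dess–Martin periodinane, CH2Cl2, 0 °C to rt; short filtration, used crude
Reagents that add atoms: none
Why: Dess–Martin oxidation of the hindered benzylic carbinol proceeds by ligand exchange on iodine without base, so the β-hydroxy aldehyde is not exposed to retro-aldol conditions, and C2, C3 and C4 are untouched because the quaternary C2 cannot enolize.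

Step 5
Reactants: 9 (2S,3S,4R)-4-(3,4-dimethoxyphenyl)-6-methoxy-2,3-dimethyl-1-oxo-7-(pivaloyloxy)-1,2,3,4-tetrahydronaphthalene-2-carbaldehyde
Product: 11 epischisandrone [(2R,3S,4R)-4-(3,4-dimethoxyphenyl)-7-hydroxy-6-methoxy-2,3-dimethyl-3,4-dihydronaphthalen-1(2H)-one], via disodium enolate 10 (not isolated)
Conditions: NaOMe (3 equiv), degassed MeOH, rt to 40 °C; then 1 M HCl
Reagents that add atoms: none
Why: Retro-Claisen deformylation, in which methoxide adds to the unhindered, non-enolizable formyl group and expels the aryl ketone enolate 10 while the aryl pivalate is transesterified, and reversible protonation of 10 under thermodynamic control should place the 2-methyl group trans to the 3-methyl group, since the all-trans tetralone carries both methyls and the aryl group (pseudo)equatorial on the half-chair of ring B and C3 and C4 are not acidic under these conditions.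

Compound list
1 | 2-bromo-5-hydroxy-4-methoxybenzaldehyde (6-bromoisovanillin) | COc1cc(Br)c(C=O)cc1O | starting material
2 | 4-bromo-5-formyl-2-methoxyphenyl pivalate | COc1cc(Br)c(C=O)cc1OC(=O)C(C)(C)C | intermediate
3 | 3,4-dimethoxybenzyl chloride | COc1ccc(CCl)cc1OC | starting material
4 | (3,4-dimethoxybenzyl)zinc chloride, LiCl-solubilized, not isolated | COc1ccc(C[Zn]Cl)cc1OC | intermediate
5 | 4-(3,4-dimethoxybenzyl)-5-formyl-2-methoxyphenyl pivalate | COc1cc(Cc2ccc(OC)c(OC)c2)c(C=O)cc1OC(=O)C(C)(C)C | intermediate
6 | tiglic aldehyde, (E)-2-methylbut-2-enal | C/C=C(\C)C=O | starting material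
7 | (E,E)-hydroxy-o-quinodimethane (photoenol of 5, hydroxyl and aryl both outward; held on titanium as its dienolate, not isolated) | O/C=C1\C=C(OC(=O)C(C)(C)C)C(OC)=C/C1=C\c1ccc(OC)c(OC)c1 | intermediate
8 | (1S,2R,3S,4R)-4-(3,4-dimethoxyphenyl)-1-hydroxy-6-methoxy-2,3-dimethyl-7-(pivaloyloxy)-1,2,3,4-tetrahydronaphthalene-2-carbaldehyde (hydroxyl, formyl and aryl cis; 3-methyl trans to aryl) | COc1cc2c(cc1OC(=O)C(C)(C)C)[C@H](O)[C@](C)(C=O)[C@@H](C)[C@@H]2c1ccc(OC)c(OC)c1 | intermediate
9 | (2S,3S,4R)-4-(3,4-dimethoxyphenyl)-6-methoxy-2,3-dimethyl-1-oxo-7-(pivaloyloxy)-1,2,3,4-tetrahydronaphthalene-2-carbaldehyde | COc1cc2c(cc1OC(=O)C(C)(C)C)C(=O)[C@](C)(C=O)[C@@H](C)[C@@H]2c1ccc(OC)c(OC)c1 | intermediate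
10 | disodium enolate-phenolate of the deformylated, depivaloylated tetralone (3S,4R), not isolated | COc1cc2c(cc1[O-])C([O-])=C(C)[C@@H](C)[C@@H]2c1ccc(OC)c(OC)c1.[Na+].[Na+] | intermediate
11 | epischisandrone, (2R,3S,4R)-4-(3,4-dimethoxyphenyl)-7-hydroxy-6-methoxy-2,3-dimethyl-3,4-dihydronaphthalen-1(2H)-one (2-methyl, 3-methyl and 4-aryl all trans) | COc1cc2c(cc1O)C(=O)[C@H](C)[C@@H](C)[C@@H]2c1ccc(OC)c(OC)c1 | target

Total step count: 5. Longest linear sequence: 5 steps (1 → 2 → 5 → 8 → 9 → 11).

Steps most likely to fail

Step 3. The α-branched, β-substituted enal may be engaged too slowly by the titanium-bound dienol, so that reketonization of 7 wins and the chiral complex discriminates the diene faces poorly. The fallback replaces catalyst control by resolution. It sets out from 5 and runs the ligand-free Ti(Oi-Pr)4-promoted photoenolization/Diels–Alder reaction with 6 (hν 366 nm, toluene, rt), which should give the racemic adduct F1 with the same relative configuration. Preparative supercritical-fluid chromatography of this carbinol on an amylose tris(3,5-dimethylphenylcarbamate) phase then returns to the route at 8.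

Step 5. Protonation of enolate 10 under kinetic control, from the face anti to the 3-methyl group, leads to the 2,3-cis epimer, and equilibration may stop at a mixture; the phenolate may also autoxidize at the doubly benzylic C4. The fallback fixes C2 in the cycloaddition instead of by equilibration. It sets out from 5, which under the conditions of step 3 with (E)-but-2-enal in place of 6 should give the endo 2-formyl-3-methyl carbinol F2, whose formyl group is trans to the 3-methyl group. Condensation with TsNHNH2 (EtOH, rt) gives the tosylhydrazone F3, and reduction with catecholborane followed by NaOAc·3H2O turns the formyl carbon into the 2-methyl group without touching C2, giving the 2,3-trans-dimethyl carbinol F4. Dess–Martin oxidation gives O-pivaloyl epischisandrone F5, and ammonolysis of the aryl ester (NH3, MeOH, 0 °C to rt), weakly basic enough to leave the ketone essentially unenolized, comes back to the route at 11.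

Step 2. Wurtz-type homocoupling may accompany zinc insertion into the electron-rich benzylic chloride, and the benzylzinc reagent may add to the aldehyde before it transmetalates. The fallback uses an aldehyde-inert boron nucleophile. It sets out from 3, which on Pd-catalysed borylation with B2pin2 (Pd2(dba)3, tris(4-methoxyphenyl)phosphine, KOAc, toluene, 50 °C) should give the benzylboronic pinacol ester F6. Suzuki–Miyaura coupling of F6 with 2 (Pd(dppf)Cl2, K3PO4, dioxane/H2O, 80 °C) comes back to the route at 5.

Further compounds
F1 | step 3 | racemic adduct (±)-8, equimolar mixture of 8 and its mirror image | COc1cc2c(cc1OC(=O)C(C)(C)C)[C@H](O)[C@](C)(C=O)[C@@H](C)[C@@H]2c1ccc(OC)c(OC)c1.COc1cc2c(cc1OC(=O)C(C)(C)C)[C@@H](O)[C@@](C)(C=O)[C@H](C)[C@H]2c1ccc(OC)c(OC)c1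
F2 | step 5 | 4-(3,4-dimethoxyphenyl)-1-hydroxy-6-methoxy-3-methyl-7-(pivaloyloxy)-1,2,3,4-tetrahydronaphthalene-2-carbaldehyde, hydroxyl, formyl and aryl cis, 3-methyl trans to both neighbours | COc1cc2c(cc1OC(=O)C(C)(C)C)[C@H](O)[C@H](C=O)[C@@H](C)[C@@H]2c1ccc(OC)c(OC)c1
F3 | step 5 | (E)-tosylhydrazone of F2 | COc1cc2c(cc1OC(=O)C(C)(C)C)[C@H](O)[C@H](/C=N/NS(=O)(=O)c1ccc(C)cc1)[C@@H](C)[C@@H]2c1ccc(OC)c(OC)c1
F4 | step 5 | 8-(3,4-dimethoxyphenyl)-5-hydroxy-3-methoxy-6,7-dimethyl-5,6,7,8-tetrahydronaphthalen-2-yl pivalate, 2,3-trans-3,4-trans carbinol (tetralin numbering) | COc1cc2c(cc1OC(=O)C(C)(C)C)[C@H](O)[C@H](C)[C@@H](C)[C@@H]2c1ccc(OC)c(OC)c1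
F5 | step 5 | O-pivaloyl epischisandrone, (2R,3S,4R) | COc1cc2c(cc1OC(=O)C(C)(C)C)C(=O)[C@H](C)[C@@H](C)[C@@H]2c1ccc(OC)c(OC)c1
F6 | step 2 | 2-(3,4-dimethoxybenzyl)-4,4,5,5-tetramethyl-1,3,2-dioxaborolane | COc1ccc(CB2OC(C)(C)C(C)(C)O2)cc1OC
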